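**Retrosynthetic overview**

1. Target 17 comes from its C6 benzyl ether 16; the last step frees the phenol that lies between the C5 and C7 methoxy groups.
2. Ring C of 16 is cut at two bonds at once, O1–C8a and C4–C4a. Ring A becomes the unsymmetrical aryne 13 (from ortho-silylaryl triflate 7), and the O1–C2–C3–C4 chain with ring B becomes the potassium alkoxide of the (S)-β-hydroxy morpholine amide 11. The alkoxide adds to the aryne, and the aryl anion so formed closes ring C on the amide carbonyl.
3. Enabling feature: C8a and C4a are neighbouring carbons of ring A carrying the ether oxygen O1 and the ketone carbon C4, which is the imprint of an aryne. The methoxy group on C5 beside C4a, against hydrogen on C8 beside C8a, sends oxygen to C8a and the carbanion to C4a. The single stereocentre C2 is a carbinol carbon that is set beforehand and carried through untouched.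
4. 11 comes from β-keto ester 8 and morpholine 9, then asymmetric transfer hydrogenation. 7 comes from aldehyde 1 by bromination, Baeyer–Villiger oxidation and retro-Brook silyl shift with triflation.
5. Ring order: rings A and B are bought; ring C (the pyranone) is the only ring made, in step 6.

Key step: step 6

Assumption: the stereocentre as drawn is read as (2S) (flavanone numbering is used throughout), and compounds 1 and 8 are taken as catalogue chemicals (1 is otherwise one benzylation away from syringaldehyde).

**Route**

Step 1
Reactants: 1 4-(benzyloxy)-3,5-dimethoxybenzaldehyde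
Product: 2 4-(benzyloxy)-2-bromo-3,5-dimethoxybenzaldehyde
Conditions: NBS, MeCN, rt
Reagents that add atoms: N-bromosuccinimide, O=C1CCC(=O)N1Br
Why: Electrophilic aromatic bromination; the two free positions of the ring are equivalent by symmetry, each ortho to one methoxy group and para to the other, and the aldehyde plus the first bromine should hold the reaction at monobromination.

Step 2
Reactants: 2 4-(benzyloxy)-2-bromo-3,5-dimethoxybenzaldehyde
Product: 4 4-(benzyloxy)-2-bromo-3,5-dimethoxyphenol, via aryl formate 3 (not isolated)
Conditions: mCPBA, CH2Cl2, 0 °C to rt; then K2CO3 (cat.), MeOH, rt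
Reagents that add atoms: meta-chloroperoxybenzoic acid, OOC(=O)c1cccc(Cl)c1
Why: Baeyer–Villiger (Dakin-type) oxidation; the electron-rich aryl group migrates in the Criegee intermediate to give the aryl formate, which catalytic methanolysis should convert to the phenol.

Step 3
Reactants: 4 4-(benzyloxy)-2-bromo-3,5-dimethoxyphenol
Product: 7 4-(benzyloxy)-3,5-dimethoxy-2-(trimethylsilyl)phenyl trifluoromethanesulfonate, via aryl trimethylsilyl ether 5 (not isolated), via lithium ortho-silylphenoxide 6 (not isolated)
Conditions: HMDS, THF, 70 °C, evaporate; n-BuLi, THF, −100 °C; Tf2O, −100 °C to rt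
Reagents that add atoms: hexamethyldisilazane, C[Si](C)(C)N[Si](C)(C)C; trifluoromethanesulfonic anhydride, O=S(=O)(OS(=O)(=O)C(F)(F)F)C(F)(F)F
Why: O-silylation, bromine–lithium exchange and retro-Brook 1,3 O-to-C silyl shift give the ortho-silyl phenoxide, which Tf2O traps; this is the standard route from ortho-bromophenols to ortho-silylaryl triflate aryne precursors.

Step 4
Reactants: 8 ethyl 3-(3,4-dimethoxyphenyl)-3-oxopropanoate; 9 morpholine
Product: 10 1-(3,4-dimethoxyphenyl)-3-(morpholin-4-yl)propane-1,3-dione
Conditions: DMAP (0.3 equiv), toluene, reflux, EtOH distilled off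
Reagents that add atoms: none
Why: DMAP-promoted aminolysis of a β-keto ester (acyl substitution, possibly through the acylketene), driven by removal of ethanol.

Step 5
Reactants: 10 1-(3,4-dimethoxyphenyl)-3-(morpholin-4-yl)propane-1,3-dione
Product: 11 (3S)-3-(3,4-dimethoxyphenyl)-3-hydroxy-1-(morpholin-4-yl)propan-1-one
Conditions: RuCl(p-cymene)[(S,S)-TsDPEN] (1 mol%), HCO2H/Et3N (5:2), CH2Cl2, 30 °C
Reagents that add atoms: none
Why: Noyori asymmetric transfer hydrogenation of an aryl ketone; the aryl group is held against the cymene ligand by a CH–π contact in the outer-sphere transition state, so the (S,S)-ligand should deliver hydride to the same face as with acetophenone and set the (S)-carbinol (aryl outranks the CH2C(O)N arm, so the descriptor is the same).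

Step 6
Reactants: 11 (3S)-3-(3,4-dimethoxyphenyl)-3-hydroxy-1-(morpholin-4-yl)propan-1-one; 7 4-(benzyloxy)-3,5-dimethoxy-2-(trimethylsilyl)phenyl trifluoromethanesulfonate
Product: 16 (2S)-6-(benzyloxy)-2-(3,4-dimethoxyphenyl)-5,7-dimethoxy-2,3-dihydro-4H-chromen-4-one, via potassium alkoxide 12 (not isolated), via aryne 13 (not isolated), via aryl anion 14 (not isolated), via hemiaminal alkoxide 15 (not isolated)
Conditions: 11 (1.3 equiv), KH (1.3 equiv), THF, 0 °C; CsF (3 equiv), 18-crown-6 (3 equiv), 7 added slowly, 0 °C to rt; AcOH, −20 °C, then aq NaHCO3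
Reagents that add atoms: none
Why: Proposed new method: fluoride removes the silyl group of 7 and triflate leaves to give aryne 13; the pre-formed alkoxide 12 adds to the aryne carbon remote from the flanking methoxy group (the future C8a), and the aryl anion 14, which sits ortho to that methoxy group (the future C4a), attacks the morpholine amide carbonyl to form the C4–C4a bond and close ring C as hemiaminal alkoxide 15, which releases the ketone only on the acetic acid quench. The closest known reaction types are the annulation of arynes with ortho-hydroxybenzoates and ortho-aminobenzoates to xanthones and acridones (heteroatom addition, then acyl substitution by the aryl anion), the insertion of arynes into amide N–C(O) bonds, and the Parham cyclization of an aryllithium onto a tethered tertiary amide; new here is a secondary aliphatic alkoxide of an aldol-type amide as the partner. Ring C closes by a 6-exo-trig addition of the aryl carbanion to the exocyclic C=O. No stereocentre of the product is created: C2 comes from 11 with its C–O and C–H bonds untouched, and the transient C4 hemiaminal centre is destroyed on work-up. The step needs regioselective addition to the unsymmetrical aryne, secured by the inductive pull of the C5 methoxy group on one side of the triple bond against hydrogen on the other, which distorts the aryne so that the nucleophile takes the distal carbon and the charge develops beside oxygen; it also needs acylation to outrun proton transfer, secured by the aprotic medium (KH leaves no conjugate acid) and the six-membered closure. The morpholine amide is chosen because its tetrahedral adduct persists without chelation, so the base-labile flavanone (enolisation, retro-oxa-Michael opening, racemisation at C2) should never meet the alkoxide.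

Step 7
Reactants: 16 (2S)-6-(benzyloxy)-2-(3,4-dimethoxyphenyl)-5,7-dimethoxy-2,3-dihydro-4H-chromen-4-one
Product: 17 (2S)-2-(3,4-dimethoxyphenyl)-6-hydroxy-5,7-dimethoxy-2,3-dihydro-4H-chromen-4-one
Conditions: H2 (1 atm), 10% Pd/C, EtOAc, rt, stopped at full conversion
Reagents that add atoms: none
Why: Hydrogenolysis of an aryl benzyl ether under neutral conditions; the primary benzyl–oxygen bond should cleave well before the hindered secondary C2–O1 bond of ring C, and C2 is not epimerisable under these conditions.

**Compound list**

1 | 4-(benzyloxy)-3,5-dimethoxybenzaldehyde | COc1cc(C=O)cc(OC)c1OCc1ccccc1 | starting material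
2 | 4-(benzyloxy)-2-bromo-3,5-dimethoxybenzaldehyde | COc1cc(C=O)c(Br)c(OC)c1OCc1ccccc1 | intermediate
3 | 4-(benzyloxy)-2-bromo-3,5-dimethoxyphenyl formate | COc1cc(OC=O)c(Br)c(OC)c1OCc1ccccc1 | intermediate
4 | 4-(benzyloxy)-2-bromo-3,5-dimethoxyphenol | COc1cc(O)c(Br)c(OC)c1OCc1ccccc1 | intermediate
5 | [4-(benzyloxy)-2-bromo-3,5-dimethoxyphenoxy]trimethylsilane | COc1cc(O[Si](C)(C)C)c(Br)c(OC)c1OCc1ccccc1 | intermediate
6 | lithium 4-(benzyloxy)-3,5-dimethoxy-2-(trimethylsilyl)phenoxide | [Li+].COc1cc([O-])c([Si](C)(C)C)c(OC)c1OCc1ccccc1 | intermediate
7 | 4-(benzyloxy)-3,5-dimethoxy-2-(trimethylsilyl)phenyl trifluoromethanesulfonate | COc1cc(OS(=O)(=O)C(F)(F)F)c([Si](C)(C)C)c(OC)c1OCc1ccccc1 | intermediate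
8 | ethyl 3-(3,4-dimethoxyphenyl)-3-oxopropanoate | CCOC(=O)CC(=O)c1ccc(OC)c(OC)c1 | starting material
9 | morpholine | C1COCCN1 | starting material
10 | 1-(3,4-dimethoxyphenyl)-3-(morpholin-4-yl)propane-1,3-dione | COc1ccc(C(=O)CC(=O)N2CCOCC2)cc1OC | intermediate
11 | (3S)-3-(3,4-dimethoxyphenyl)-3-hydroxy-1-(morpholin-4-yl)propan-1-one | COc1ccc([C@@H](O)CC(=O)N2CCOCC2)cc1OC | intermediate
12 | potassium (1S)-1-(3,4-dimethoxyphenyl)-3-(morpholin-4-yl)-3-oxopropan-1-olate | [K+].COc1ccc([C@@H]([O-])CC(=O)N2CCOCC2)cc1OC | intermediate
13 | 4-(benzyloxy)-3,5-dimethoxybenzyne (1,2-didehydrobenzene; triple bond between the former C–OTf and C–Si carbons) | COC1=CC#CC(OC)=C1OCc1ccccc1 | intermediate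
14 | potassium 3-(benzyloxy)-6-{[(1S)-1-(3,4-dimethoxyphenyl)-3-(morpholin-4-yl)-3-oxopropyl]oxy}-2,4-dimethoxybenzen-1-ide (carbanion ortho to methoxy and to the new ether oxygen) | [K+].COc1ccc([C@H](CC(=O)N2CCOCC2)Oc2cc(OC)c(OCc3ccccc3)c(OC)[c-]2)cc1OC | intermediate
15 | potassium (2S)-6-(benzyloxy)-2-(3,4-dimethoxyphenyl)-5,7-dimethoxy-4-(morpholin-4-yl)-3,4-dihydro-2H-chromen-4-olate (C4 configuration undefined) | [K+].COc1ccc([C@@H]2CC([O-])(N3CCOCC3)c3c(cc(OC)c(OCc4ccccc4)c3OC)O2)cc1OC | intermediate
16 | (2S)-6-(benzyloxy)-2-(3,4-dimethoxyphenyl)-5,7-dimethoxy-2,3-dihydro-4H-chromen-4-one | COc1ccc([C@@H]2CC(=O)c3c(cc(OC)c(OCc4ccccc4)c3OC)O2)cc1OC | intermediate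
17 | (2S)-2-(3,4-dimethoxyphenyl)-6-hydroxy-5,7-dimethoxy-2,3-dihydro-4H-chromen-4-one | COc1ccc([C@@H]2CC(=O)c3c(cc(OC)c(O)c3OC)O2)cc1OC | target

**Step count**

Total steps: 7. Longest linear sequence: 5 (steps 1, 2, 3, 6, 7).

**Steps most likely to fail**

Step 6. What may go wrong: proton transfer to the aryl anion, for instance from the C3 methylene of the same molecule, could outrun ring closure and be followed by elimination of the aryloxide. The crown-complexed alkoxide could undergo retro-aldol fragmentation and lose enantiopurity. The alkoxide could attack the triflate sulfur in place of the silicon-triggered elimination. The hemiaminal alkoxide could add to a second aryne. The fallback makes the same aryl–acyl bond by known chemistry and sets out from ketoamide 10 and bromophenol 4. Noyori transfer hydrogenation of 10 with RuCl(p-cymene)[(R,R)-TsDPEN] should give (3R)-3-(3,4-dimethoxyphenyl)-3-hydroxy-1-(morpholin-4-yl)propan-1-one F1. Mitsunobu etherification of F1 with 4 (PPh3, DIAD, THF, 0 °C) should proceed with inversion at the carbinol carbon to give (3S)-3-[4-(benzyloxy)-2-bromo-3,5-dimethoxyphenoxy]-3-(3,4-dimethoxyphenyl)-1-(morpholin-4-yl)propan-1-one F2. Treatment with n-BuLi in THF at −78 °C should effect bromine–lithium exchange to the aryllithium F3, which closes on the tethered amide (Parham cyclization) to the lithium hemiaminal alkoxide F4. Acetic acid quench returns the route at compound 16. The low temperature in the Mitsunobu step is meant to limit ionisation of the electron-rich benzylic carbinol.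

Step 7. What may go wrong: hydrogenolysis could continue into the benzylic C2–O1 bond of ring C (ring opening), or the aryl ketone could be reduced. The fallback replaces reduction by Lewis-acid debenzylation with a cation trap and runs from compound 16 directly to compound 17 (no new compound, F0): BCl3 and pentamethylbenzene in CH2Cl2 at −78 °C, short reaction time, methanol quench. The benzyl cation is captured by the arene, and the methyl ethers, including the one on C5 beside the carbonyl, should survive at this temperature.

Step 5. What may go wrong: the electron-rich, partly enolised β-keto amide could be reduced slowly or with insufficient facial selectivity, and the acidic formic acid medium could erode the configuration of the electron-rich benzylic carbinol. The fallback changes substrate, mechanism and order of events. It sets out from β-keto ester 8: hydrogenation with H2 and RuCl2[(R)-BINAP] in EtOH (chelation-controlled inner-sphere reduction of the β-keto ester) should give ethyl (3S)-3-(3,4-dimethoxyphenyl)-3-hydroxypropanoate F5. This is the same facial sense that gives (R)-3-hydroxybutanoates; the descriptor is (S) here because aryl outranks the ester arm. Aminolysis of F5 with morpholine and AlMe3 in toluene (0 to 60 °C) comes back to the route at compound 11.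

**Further compounds**

F1 | step 6 | (3R)-3-(3,4-dimethoxyphenyl)-3-hydroxy-1-(morpholin-4-yl)propan-1-one | COc1ccc([C@H](O)CC(=O)N2CCOCC2)cc1OC
F2 | step 6 | (3S)-3-[4-(benzyloxy)-2-bromo-3,5-dimethoxyphenoxy]-3-(3,4-dimethoxyphenyl)-1-(morpholin-4-yl)propan-1-one | COc1ccc([C@H](CC(=O)N2CCOCC2)Oc2cc(OC)c(OCc3ccccc3)c(OC)c2Br)cc1OC
F3 | step 6 | lithium 3-(benzyloxy)-6-{[(1S)-1-(3,4-dimethoxyphenyl)-3-(morpholin-4-yl)-3-oxopropyl]oxy}-2,4-dimethoxybenzen-1-ide (aryllithium) | [Li+].COc1ccc([C@H](CC(=O)N2CCOCC2)Oc2cc(OC)c(OCc3ccccc3)c(OC)[c-]2)cc1OC
F4 | step 6 | lithium (2S)-6-(benzyloxy)-2-(3,4-dimethoxyphenyl)-5,7-dimethoxy-4-(morpholin-4-yl)-3,4-dihydro-2H-chromen-4-olate | [Li+].COc1ccc([C@@H]2CC([O-])(N3CCOCC3)c3c(cc(OC)c(OCc4ccccc4)c3OC)O2)cc1OC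
F0 | step 7 | none | none
F5 | step 5 | ethyl (3S)-3-(3,4-dimethoxyphenyl)-3-hydroxypropanoate | CCOC(=O)C[C@H](O)c1ccc(OC)c(OC)c1
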